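The route rests on assembling the open chain C1(O)–C2(CH3)–C3(O), attached at C1 to the 3,4,5-trimethoxyphenyl ring, by three one-carbon insertions into a carbon–boron bond under one (R,R)-1,2-dicyclohexylethanediol director. The feature used is the 1,2-anti/2,3-syn stereotriad C1–C2–C3, the pattern that insertions of identical sense produce when alkoxide, methyl and methyl are the nucleophiles. In the key step a CHCl unit enters the C1–B bond (C1–C2 formed) and methyl then expels chloride (C2–CH3 formed, C2 set); no ring closes. Its precursor is the benzylic boronate ArCH(OPMB)–B(diol) with C1 already R. Boron is kept as the mask of the C3 hydroxyl until C1–OH alone has been veratroylated.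

Key step: step 4

Assumption: the target is the (1R,2R,3S) ester (C1 = aryl carbinol carbon bearing the veratroate, C2 = methyl carbon, C3 = hydroxyl carbon), and the (R,R) diol is taken to give the αS chloride in every insertion, its usual sense; all descriptors below follow from that, with inversion at each displacement and retention at each 1,2-shift of carbon.

Step 1
Reactants: 1 3,4,5-trimethoxyphenylboronic acid; 2 (1R,2R)-1,2-dicyclohexylethane-1,2-diol
Product: 3 (4R,5R)-4,5-dicyclohexyl-2-(3,4,5-trimethoxyphenyl)-1,3,2-dioxaborolane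
Conditions: MgSO4, Et2O, rt
Reagents that add atoms: (1R,2R)-1,2-dicyclohexylethane-1,2-diol, O[C@H](C1CCCCC1)[C@H](O)C1CCCCC1
Why: Boronic ester formation from a boronic acid and a 1,2-diol is a condensation pulled to completion by the drying agent, and it leaves the two diol stereocentres untouched.

Step 2
Reactants: 3 (4R,5R)-4,5-dicyclohexyl-2-(3,4,5-trimethoxyphenyl)-1,3,2-dioxaborolane; 4 dichloromethane
Product: 5 (4R,5R)-2-[(S)-chloro(3,4,5-trimethoxyphenyl)methyl]-4,5-dicyclohexyl-1,3,2-dioxaborolane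
Conditions: CH2Cl2, n-BuLi, THF, −100 °C; 3; ZnCl2, −100 °C → rt; crude used at once
Reagents that add atoms: dichloromethane, ClCCl
Why: In this Matteson homologation (dichloromethyl)lithium adds to boron and zinc chloride promotes the 1,2-shift of the aryl group with loss of the chloride chosen by the C2-symmetric diol, which should set the benzylic carbon as S, while the zinc salt also binds the free chloride that would epimerise this benzylic chloride.

Step 3
Reactants: 5 (4R,5R)-2-[(S)-chloro(3,4,5-trimethoxyphenyl)methyl]-4,5-dicyclohexyl-1,3,2-dioxaborolane; 6 4-methoxybenzyl alcohol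
Product: 7 (4R,5R)-4,5-dicyclohexyl-2-[(R)-(4-methoxybenzyloxy)(3,4,5-trimethoxyphenyl)methyl]-1,3,2-dioxaborolane
Conditions: 6, n-BuLi, THF, 0 °C; then 5, −78 °C → rt
Reagents that add atoms: 4-methoxybenzyl alcohol, COc1ccc(CO)cc1
Why: In this alkoxide displacement of an α-chloro boronic ester the lithium alkoxide adds to boron and its oxygen shifts to carbon with expulsion of chloride and inversion, so the S chloride should give the R ether at C1, the cold addition of excess alkoxide letting substitution outrun epimerisation.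

Step 4
Reactants: 7 (4R,5R)-4,5-dicyclohexyl-2-[(R)-(4-methoxybenzyloxy)(3,4,5-trimethoxyphenyl)methyl]-1,3,2-dioxaborolane; 4 dichloromethane; 8 methylmagnesium bromide
Product: 10 (4R,5R)-4,5-dicyclohexyl-2-[(1R,2S)-1-(4-methoxybenzyloxy)-1-(3,4,5-trimethoxyphenyl)propan-2-yl]-1,3,2-dioxaborolane, via second-cycle α-chloro boronate 9 (not isolated)
Conditions: CH2Cl2, n-BuLi, THF, −100 °C; 7; ZnCl2 (3–4 equiv), −100 °C → rt; then MeMgBr, −78 °C → rt
Reagents that add atoms: dichloromethane, ClCCl; methylmagnesium bromide, C[Mg]Br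
Why: (Dichloromethyl)lithium adds to the boron of 7 and, on warming with zinc chloride, C1 migrates from boron to the carbenoid carbon with loss of one chloride, which forms C1–C2 with retention at C1 and gives chloride 9; methylmagnesium bromide then adds to boron and methyl shifts to C2 with inversion, which forms C2–CH3. The closest known reaction type is the Matteson asymmetric homologation of α-alkoxy boronic esters of C2-symmetric diols followed by Grignard displacement. No ring is closed. The new stereocentre C2 is controlled by the (R,R) diol, which decides which of the two diastereotopic chlorides leaves in the zinc-assisted shift (αS chloride), and by the stereospecific invertive displacement, so C2 should come out S with the C1–O and C2–CH3 bonds anti. The step needs both 1,2-shifts to outrun chloride-induced epimerisation of 9 and loss of the β-alkoxy group from the methyl borate; an ether as the poor leaving group at C1, enough zinc chloride to occupy both ether oxygens and bind free chloride, and addition of the Grignard reagent at −78 °C should secure this.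

Step 5
Reactants: 10 (4R,5R)-4,5-dicyclohexyl-2-[(1R,2S)-1-(4-methoxybenzyloxy)-1-(3,4,5-trimethoxyphenyl)propan-2-yl]-1,3,2-dioxaborolane; 4 dichloromethane; 8 methylmagnesium bromide
Product: 12 (4R,5R)-4,5-dicyclohexyl-2-[(2S,3R,4R)-4-(4-methoxybenzyloxy)-3-methyl-4-(3,4,5-trimethoxyphenyl)butan-2-yl]-1,3,2-dioxaborolane, via third-cycle α-chloro boronate 11 (not isolated)
Conditions: CH2Cl2, n-BuLi, THF, −100 °C; 10; ZnCl2 (3–4 equiv), −100 °C → rt; then MeMgBr, −78 °C → rt
Reagents that add atoms: dichloromethane, ClCCl; methylmagnesium bromide, C[Mg]Br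
Why: A second Matteson homologation and Grignard displacement on a β-alkoxy secondary alkylboronate, an established substrate class for this reaction, should again give the αS chloride under the same director and then the S carbon–boron centre by inversion, which places the C3–B bond syn to C2–CH3, low temperature holding back β-alkoxy elimination.

Step 6
Reactants: 12 (4R,5R)-4,5-dicyclohexyl-2-[(2S,3R,4R)-4-(4-methoxybenzyloxy)-3-methyl-4-(3,4,5-trimethoxyphenyl)butan-2-yl]-1,3,2-dioxaborolane
Product: 13 (1R,2R,3S)-3-[(4R,5R)-4,5-dicyclohexyl-1,3,2-dioxaborolan-2-yl]-2-methyl-1-(3,4,5-trimethoxyphenyl)butan-1-ol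
Conditions: DDQ (1.2 equiv), CH2Cl2/pH 7 buffer, 0 °C
Reagents that add atoms: none
Why: Oxidative cleavage of a 4-methoxybenzyl ether by DDQ proceeds by hydride abstraction from the unhindered anisyl CH2 and hydrolysis of the oxocarbenium ion, alkylboronic esters are inert to the quinone, and no stereocentre is involved.

Step 7
Reactants: 13 (1R,2R,3S)-3-[(4R,5R)-4,5-dicyclohexyl-1,3,2-dioxaborolan-2-yl]-2-methyl-1-(3,4,5-trimethoxyphenyl)butan-1-ol; 14 3,4-dimethoxybenzoyl chloride
Product: 15 (1R,2R,3S)-3-[(4R,5R)-4,5-dicyclohexyl-1,3,2-dioxaborolan-2-yl]-2-methyl-1-(3,4,5-trimethoxyphenyl)butyl 3,4-dimethoxybenzoate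
Conditions: 14, Et3N, DMAP, CH2Cl2, 0 °C → rt
Reagents that add atoms: 3,4-dimethoxybenzoyl chloride, COc1ccc(C(Cl)=O)cc1OC
Why: DMAP-catalysed acylation of an alcohol by an acid chloride meets only one hydroxyl here, because the C3 oxygen is still a carbon–boron bond, and it forms the ester at oxygen without touching the C1–O bond, so C1 stays R.

Step 8
Reactants: 15 (1R,2R,3S)-3-[(4R,5R)-4,5-dicyclohexyl-1,3,2-dioxaborolan-2-yl]-2-methyl-1-(3,4,5-trimethoxyphenyl)butyl 3,4-dimethoxybenzoate; 16 hydrogen peroxide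
Product: 17 (1R,2R,3S)-3-hydroxy-2-methyl-1-(3,4,5-trimethoxyphenyl)butyl 3,4-dimethoxybenzoate
Conditions: 30% H2O2, pH 7 phosphate buffer, THF, 0 °C → rt
Reagents that add atoms: hydrogen peroxide, OO
Why: Peroxide oxidation of an alkylboronic ester moves C3 from boron to oxygen with retention, so the 3S alcohol should result, and the neutral buffer protects the benzylic veratroate from hydrolysis and 1,3-acyl shift while the borate hydrolyses and releases the diol.

Compound list
1 | 3,4,5-trimethoxyphenylboronic acid | COc1cc(B(O)O)cc(OC)c1OC | starting material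
2 | (1R,2R)-1,2-dicyclohexylethane-1,2-diol, (R,R)-DICHED | O[C@H](C1CCCCC1)[C@H](O)C1CCCCC1 | starting material
3 | (4R,5R)-4,5-dicyclohexyl-2-(3,4,5-trimethoxyphenyl)-1,3,2-dioxaborolane | COc1cc(B2O[C@H](C3CCCCC3)[C@@H](C3CCCCC3)O2)cc(OC)c1OC | intermediate
4 | dichloromethane | ClCCl | starting material
5 | (4R,5R)-2-[(S)-chloro(3,4,5-trimethoxyphenyl)methyl]-4,5-dicyclohexyl-1,3,2-dioxaborolane | COc1cc([C@@H](Cl)B2O[C@H](C3CCCCC3)[C@@H](C3CCCCC3)O2)cc(OC)c1OC | intermediate
6 | 4-methoxybenzyl alcohol | COc1ccc(CO)cc1 | starting material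
7 | (4R,5R)-4,5-dicyclohexyl-2-[(R)-(4-methoxybenzyloxy)(3,4,5-trimethoxyphenyl)methyl]-1,3,2-dioxaborolane | COc1ccc(CO[C@@H](c2cc(OC)c(OC)c(OC)c2)B2O[C@H](C3CCCCC3)[C@@H](C3CCCCC3)O2)cc1 | intermediate
8 | methylmagnesium bromide | C[Mg]Br | starting material
9 | (4R,5R)-2-[(1S,2S)-1-chloro-2-(4-methoxybenzyloxy)-2-(3,4,5-trimethoxyphenyl)ethyl]-4,5-dicyclohexyl-1,3,2-dioxaborolane (ether carbon unchanged in space; its descriptor changes only through the new chlorine neighbour) | COc1ccc(CO[C@@H](c2cc(OC)c(OC)c(OC)c2)[C@@H](Cl)B2O[C@H](C3CCCCC3)[C@@H](C3CCCCC3)O2)cc1 | intermediate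
10 | (4R,5R)-4,5-dicyclohexyl-2-[(1R,2S)-1-(4-methoxybenzyloxy)-1-(3,4,5-trimethoxyphenyl)propan-2-yl]-1,3,2-dioxaborolane | COc1ccc(CO[C@@H](c2cc(OC)c(OC)c(OC)c2)[C@H](C)B2O[C@H](C3CCCCC3)[C@@H](C3CCCCC3)O2)cc1 | intermediate
11 | (4R,5R)-2-[(1S,2S,3R)-1-chloro-3-(4-methoxybenzyloxy)-2-methyl-3-(3,4,5-trimethoxyphenyl)propyl]-4,5-dicyclohexyl-1,3,2-dioxaborolane | COc1ccc(CO[C@@H](c2cc(OC)c(OC)c(OC)c2)[C@H](C)[C@@H](Cl)B2O[C@H](C3CCCCC3)[C@@H](C3CCCCC3)O2)cc1 | intermediate
12 | (4R,5R)-4,5-dicyclohexyl-2-[(2S,3R,4R)-4-(4-methoxybenzyloxy)-3-methyl-4-(3,4,5-trimethoxyphenyl)butan-2-yl]-1,3,2-dioxaborolane | COc1ccc(CO[C@@H](c2cc(OC)c(OC)c(OC)c2)[C@H](C)[C@H](C)B2O[C@H](C3CCCCC3)[C@@H](C3CCCCC3)O2)cc1 | intermediate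
13 | (1R,2R,3S)-3-[(4R,5R)-4,5-dicyclohexyl-1,3,2-dioxaborolan-2-yl]-2-methyl-1-(3,4,5-trimethoxyphenyl)butan-1-ol | O[C@@H](c1cc(OC)c(OC)c(OC)c1)[C@H](C)[C@H](C)B1O[C@H](C2CCCCC2)[C@@H](C2CCCCC2)O1 | intermediate
14 | 3,4-dimethoxybenzoyl chloride | COc1ccc(C(Cl)=O)cc1OC | starting material
15 | (1R,2R,3S)-3-[(4R,5R)-4,5-dicyclohexyl-1,3,2-dioxaborolan-2-yl]-2-methyl-1-(3,4,5-trimethoxyphenyl)butyl 3,4-dimethoxybenzoate | COc1ccc(C(=O)O[C@@H](c2cc(OC)c(OC)c(OC)c2)[C@H](C)[C@H](C)B2O[C@H](C3CCCCC3)[C@@H](C3CCCCC3)O2)cc1OC | intermediate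
16 | hydrogen peroxide | OO | starting material
17 | (1R,2R,3S)-3-hydroxy-2-methyl-1-(3,4,5-trimethoxyphenyl)butyl 3,4-dimethoxybenzoate | COc1ccc(C(=O)O[C@@H](c2cc(OC)c(OC)c(OC)c2)[C@H](C)[C@H](C)O)cc1OC | target

Total step count: 8. Longest linear sequence: 8 steps (1 to 17).

Steps most likely to fail

Step 4. The borate at the hindered benzylic boron of 7 may form or rearrange slowly because zinc is held by the two ether oxygens and not by the departing chloride. Diastereoselection would then drop, or the methyl borate of 9 would lose its β-alkoxy group. The fallback sets out from 7 and comes back at 10; it is a lithiation–borylation with a carbenoid that already carries the methyl group. Ethyl 2,4,6-triisopropylbenzoate (CCOC(=O)c1c(C(C)C)cc(C(C)C)cc1C(C)C) is deprotonated with s-BuLi/(+)-sparteine in Et2O at −78 °C to the (R)-1-lithioethyl benzoate, which adds to the boron of 7 with retention. On warming (MgBr2·OEt2 if the shift is slow) C1 migrates to the carbenoid carbon with loss of the benzoate and inversion, which should give 10 without chloride, zinc or Grignard reagent. No new compound is made on the way (F0).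

Step 6. The oxidation may lose chemoselectivity: DDQ may abstract hydride at C1–H, which is benzylic to the trimethoxyphenyl ring and α to oxygen, or oxidise the freed C1 carbinol on to the aryl ketone. The fallback sets out from 5 and comes back at 13; it carries the C1 oxygen as an allyl ether, which is removed without an oxidant. Chloride 5 with lithium allyloxide (allyl alcohol, C=CCO, n-BuLi, THF, −78 °C → rt) should give the allyl ether boronate F1. The key step on it (LiCHCl2, ZnCl2, then MeMgBr) should give, through the α-chloro boronate F2, the methyl-bearing boronate F3. The third cycle should give, through the α-chloro boronate F4, the butan-2-yl boronate F5. Hydrogen-activated [Ir(cod)(PMePh2)2]PF6 in THF at rt isomerises the allyl group to the (E)-prop-1-enyl ether F6, which dilute HCl in aqueous acetone hydrolyses in the same flask to 13.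

Step 8. The veratroyl group may shift from O1 to the newly freed O3, or the ester may hydrolyse, if the hindered secondary boronate is oxidised only by more basic peroxide. The fallback sets out from 12 and comes back at 17; it unmasks the C3 hydroxyl before the ester exists and ends with an acidic desilylation. Oxidation of 12 with NaOH/H2O2 (THF, 0 °C) should give the C3 alcohol F7. TESCl/imidazole in DMF gives the triethylsilyl ether F8. DDQ in CH2Cl2/pH 7 buffer frees the C1 hydroxyl in the silyl ether alcohol F9. Acylation with 14 (Et3N, DMAP, CH2Cl2) gives the silylated ester F10. HF·pyridine in THF/pyridine at 0 °C then removes the silyl group without base to give 17.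

Further compounds
F0 | step 4 | none | none
F1 | step 6 | (4R,5R)-2-[(R)-(allyloxy)(3,4,5-trimethoxyphenyl)methyl]-4,5-dicyclohexyl-1,3,2-dioxaborolane | C=CCO[C@@H](c1cc(OC)c(OC)c(OC)c1)B1O[C@H](C2CCCCC2)[C@@H](C2CCCCC2)O1
F2 | step 6 | (4R,5R)-2-[(1S,2S)-2-(allyloxy)-1-chloro-2-(3,4,5-trimethoxyphenyl)ethyl]-4,5-dicyclohexyl-1,3,2-dioxaborolane | C=CCO[C@@H](c1cc(OC)c(OC)c(OC)c1)[C@@H](Cl)B1O[C@H](C2CCCCC2)[C@@H](C2CCCCC2)O1
F3 | step 6 | (4R,5R)-2-[(1R,2S)-1-(allyloxy)-1-(3,4,5-trimethoxyphenyl)propan-2-yl]-4,5-dicyclohexyl-1,3,2-dioxaborolane | C=CCO[C@@H](c1cc(OC)c(OC)c(OC)c1)[C@H](C)B1O[C@H](C2CCCCC2)[C@@H](C2CCCCC2)O1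
F4 | step 6 | (4R,5R)-2-[(1S,2S,3R)-3-(allyloxy)-1-chloro-2-methyl-3-(3,4,5-trimethoxyphenyl)propyl]-4,5-dicyclohexyl-1,3,2-dioxaborolane | C=CCO[C@@H](c1cc(OC)c(OC)c(OC)c1)[C@H](C)[C@@H](Cl)B1O[C@H](C2CCCCC2)[C@@H](C2CCCCC2)O1
F5 | step 6 | (4R,5R)-2-[(2S,3R,4R)-4-(allyloxy)-3-methyl-4-(3,4,5-trimethoxyphenyl)butan-2-yl]-4,5-dicyclohexyl-1,3,2-dioxaborolane | C=CCO[C@@H](c1cc(OC)c(OC)c(OC)c1)[C@H](C)[C@H](C)B1O[C@H](C2CCCCC2)[C@@H](C2CCCCC2)O1
F6 | step 6 | (4R,5R)-4,5-dicyclohexyl-2-[(2S,3R,4R)-3-methyl-4-[(E)-prop-1-enyloxy]-4-(3,4,5-trimethoxyphenyl)butan-2-yl]-1,3,2-dioxaborolane | C/C=C/O[C@@H](c1cc(OC)c(OC)c(OC)c1)[C@H](C)[C@H](C)B1O[C@H](C2CCCCC2)[C@@H](C2CCCCC2)O1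
F7 | step 8 | (2S,3R,4R)-4-(4-methoxybenzyloxy)-3-methyl-4-(3,4,5-trimethoxyphenyl)butan-2-ol | COc1ccc(CO[C@@H](c2cc(OC)c(OC)c(OC)c2)[C@H](C)[C@H](C)O)cc1
F8 | step 8 | triethyl{[(2S,3S,4R)-4-(4-methoxybenzyloxy)-3-methyl-4-(3,4,5-trimethoxyphenyl)butan-2-yl]oxy}silane | COc1ccc(CO[C@@H](c2cc(OC)c(OC)c(OC)c2)[C@H](C)[C@H](C)O[Si](CC)(CC)CC)cc1
F9 | step 8 | (1R,2S,3S)-2-methyl-3-(triethylsilyloxy)-1-(3,4,5-trimethoxyphenyl)butan-1-ol | O[C@@H](c1cc(OC)c(OC)c(OC)c1)[C@H](C)[C@H](C)O[Si](CC)(CC)CC
F10 | step 8 | (1R,2S,3S)-2-methyl-3-(triethylsilyloxy)-1-(3,4,5-trimethoxyphenyl)butyl 3,4-dimethoxybenzoate | COc1ccc(C(=O)O[C@@H](c2cc(OC)c(OC)c(OC)c2)[C@H](C)[C@H](C)O[Si](CC)(CC)CC)cc1OC
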